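## Analysis of the target

The target 14 is a (2S)-flavanone: ring A and the pyranone ring C form a chroman-4-one, ring B sits on C2, the hydroxyls at C7 and C4' are free, and three 3-methylbut-2-enyl (prenyl) groups are bound through their CH2 ends to C6, C8 and C3'. C2 is the only stereocentre, so nothing relative has to be controlled, but it is fragile. It is β to the C4 ketone and carries O1 as a leaving group, so base opens ring C by a retro-oxa-Michael reaction (a 4'-phenoxide can also expel O1 through a quinone methide), and re-closure gives racemate, not an epimer. The second sensitive element is the set of ortho-prenylphenols: acid adds each phenolic oxygen across the neighbouring trisubstituted alkene to give a 2,2-dimethylchroman, and O7, with a prenyl group on either side, is the most exposed. The difficulty is therefore regiochemistry under mild conditions, not the skeleton: three aryl–CH2 bonds must be made at C6, C8 and C3' and none at C5', on a molecule with two phenols, without strong base and without acid. The feature on which the plan rests is that every prenyl group is ortho to a phenolic oxygen (C6 and C8 flank O7 on ring A, C3' neighbours O4' on ring B) and is attached by its unsubstituted terminus. That is the pattern left when a 1,1-dimethylallyl group migrates from a phenolic oxygen to the adjacent ring carbon by a [3,3] shift with allylic transposition. The unprenylated parent, (S)-liquiritigenin 4, already holds rings A, B and C, both hydroxyls and C2 in the required configuration, so the synthesis reduces to three O-to-C allyl transfers on an intact flavanone.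

## Retrosynthetic reasoning

**C6–CH2 bond (14 back to 12).** The bond between C6 and the benzylic CH2 of its prenyl group is cut and the allyl unit is returned, transposed, to O7, which gives the 7-O-(1,1-dimethylallyl) ether 12. This cut comes last because in 12 the other ortho carbon of O7 (C8) is already substituted and the para carbon (C4a) is a ring-fusion atom. The forward [3,3] shift, through dienone 13, therefore has a single productive outlet. The 4'-hydroxyl stays free in 12, so no allyl group can reach C5'.

**O7–C bond (12 back to 11, then to 10 and 3).** Ether 12 is the semi-hydrogenation product of alkyne 11, and 11 comes from bis-phenol 10 and carbonate 3 by forming one O–C(tertiary) bond. A tertiary alkyl aryl ether cannot be made by direct displacement, but a copper-catalysed propargylic substitution delivers it. That is why the ether is built at the alkyne level and reduced afterwards. The forward reaction must choose O7 over O4'. The handle is acidity: the 7-hydroxyl is para to the C4 carbonyl, so with one equivalent of base essentially only the 7-phenoxide is present.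

**C8–CH2 and C3'–CH2 bonds (10 back to 6, the key disconnection).** The two aryl–CH2 bonds of 10 are cut together and each allyl group goes back to its neighbouring oxygen, giving bis-ether 6. Both can be cut at once because ring B offers two equivalent ortho carbons, and on ring A an imperfect choice between C8 and C6 is repaired later, when the second round fills the remaining position. Cutting here, and not inside ring C or between the rings, means that no skeletal bond of the flavanone and nothing at C2 has to be made. The forward step is heat on a neutral molecule and passes through 7, 8 and 9 without reagents.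

**Two O–C(tertiary) bonds (6 back to 5, then to 4 and 3).** Bis-ether 6 is the semi-hydrogenation product of bis-alkyne 5, which comes from 4 and two equivalents of 3 by the same copper-catalysed etherification. The forward reaction has to alkylate both phenols completely while C2 survives the amine base, which means low temperature and short exposure.

**Carbonate (3 back to 1).** Carbonate 3 is the O-acylation product of tertiary propargylic alcohol 1, by way of its lithium alkoxide 2. One batch serves both etherifications.

## Alternatives that were turned down

**Alternative 1:** Ring A is built instead of decorated. The disconnection removes C8–C8a, C6–C7 and C4a–C8a and leads to cyclobutenone A2 and siloxyalkyne A3. In the forward direction heat opens A2 to a vinylketene, which adds [2+2] to the electron-rich alkyne of A3. The new cyclobutenone opens again, the dienylketene closes by 6π electrocyclisation, and tautomerisation gives the resorcinol monosilyl ether A1 with both ring A prenyl groups in place.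
- For it: the positions of the two prenyl groups follow from the connectivity of A2 and A3, so the C6/C8 question never arises, and O7 (silylated) and the future O1 (free) emerge differentiated. On both points it is stronger than the chosen route, which relies on an intrinsic ortho preference and on an acidity difference.
- Against it: A1 is only ring A. Still to do are the C4a–C4 bond (ortho acylation of a crowded, acid-sensitive diprenylphenol), the C2–C3 bond (condensation with the separately prenylated aldehyde A4), ring C and the C2 stereocentre. The last needs an enantioselective oxa-Michael closure at the chalcone stage, which is reversible under the conditions that promote it. Neither A2 nor A3 is a catalogue compound.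
- Comparison: the chosen route is far shorter, because 4 supplies rings A to C and C2 ready-made, and its regiochemical weakness is neutralised because both ortho carbons of O7 end up prenylated anyway.

**Alternative 2:** The O1–C8a bond of ring C is cut, leading to bromo diol A6, whose C3 carbinol is the future C2. Forward, a copper-catalysed intramolecular aryl etherification of the Ullmann type lets that hydroxyl displace bromide and closes ring C as a six-membered ring, giving flavan-4-ol A5. Oxidation at C4 and removal of the two methoxymethyl groups would follow.
- For it: the stereocentre is a simple benzylic carbinol that can be set by asymmetric reduction or aldol chemistry, independent of a natural source. At the alcohol oxidation level there is no retro-oxa-Michael pathway, so the configuration is safer during ring closure than anywhere in a flavanone-level route. This is a real advantage over the chosen plan.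
- Against it: A6 needs a hexasubstituted bromoarene that already carries both ring A prenyl groups, so the prenylation problem is only moved to earlier intermediates. The C–O coupling must occur at a carbon flanked by a prenyl group and the benzylic chain, under hot carbonate base. The end-game needs acid to remove the acetals, which is the condition that cyclises ortho-prenylphenols, with the doubly flanked O7 set free last.
- Comparison: the step count is several times that of the chosen route, which uses no protecting group on either phenol and no oxidation-state adjustment.

**Alternative 3:** The C2–C3 bond is cut and traced back to enol acetal A8, a 4-methylene-1,3-benzodioxine in which C2 is an acetal carbon. Forward, a chiral Lewis or Brønsted acid ionises the C2–O3 bond to an O1-stabilised oxocarbenium ion paired with the aryl ketone enolate. The enolate carbon then attacks C2 (Petasis–Ferrier rearrangement), forming C2–C3, ring C and the stereocentre, and giving the bis-silyl ether A7 of the target.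
- For it: it is the most convergent option and creates C2 catalytically in the event that closes the ring. In conception it is more elegant than buying the stereocentre.
- Against it: the enantio-determining C–C bond forms inside an ion pair of an achiral cation and an achiral enolate, so all induction must come from the counter-ion, which has no secure basis for this ring system. The oxocarbenium carbon lies within reach of the C8 prenyl alkene, so Prins-type capture competes with the enolate. Acid is the reagent class that prenylphenols tolerate least. A8 itself needs methylenation of a hindered lactone-type carbonyl, and the final desilylation with fluoride is basic enough to threaten C2.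
- Comparison: the chosen route has no step of comparable uncertainty. Its stereocentre is never formed, only preserved, and its key step needs no reagent.

Key step: step 4

Remark 1: (S)-liquiritigenin 4 is assumed to be purchasable as the single enantiomer; its enantiomeric purity should be checked by chiral HPLC before use and again after steps 2, 4 and 7.

Remark 2: in step 4 the two ethers rearrange independently; intermediates 7 to 9 are written for the case that ring A reacts first, and the opposite order leads to the same product 10.

## Route

Step 1
Reactants: 1 2-methylbut-3-yn-2-ol
Product: 3 methyl 2-methylbut-3-yn-2-yl carbonate, via lithium 2-methylbut-3-yn-2-olate 2 (not isolated)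
Conditions: n-BuLi (1.0 equiv), THF, –78 °C; then ClCO2Me, –78 °C → rt
Reagents that add atoms: methyl chloroformate, COC(=O)Cl; n-butyllithium, [Li]CCCC (its lithium stays only in intermediate 2)
Why: Carbonate formation by acylation of a lithium alkoxide with a chloroformate; one equivalent of n-BuLi removes only the hydroxyl proton, which is far more acidic than the alkyne C–H, and the tertiary alkoxide should be acylated cleanly in the cold.

Step 2
Reactants: 4 (S)-liquiritigenin [(2S)-7,4'-dihydroxyflavanone]; 3 methyl 2-methylbut-3-yn-2-yl carbonate
Product: 5 (2S)-7,4'-bis(2-methylbut-3-yn-2-yloxy)flavanone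
Conditions: 3 (3 equiv), DBU (2.6 equiv), CuCl2·2H2O (2 mol%), MeCN, 0 °C
Reagents that add atoms: none
Why: Copper-catalysed propargylic etherification: a copper acetylide of 3 loses methyl carbonate to give a copper allenylidene, which each phenoxide attacks at the tertiary carbon; this is the established route to aryl tertiary-propargyl ethers and serves the electron-poor 7-hydroxyl as well as the 4'-hydroxyl. DBU is the base with which this reaction turns over, so C2 is protected by low temperature, short contact and near-stoichiometric base and not by base strength; no new stereocentre is formed.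

Step 3
Reactants: 5 (2S)-7,4'-bis(2-methylbut-3-yn-2-yloxy)flavanone
Product: 6 (2S)-7,4'-bis(2-methylbut-3-en-2-yloxy)flavanone
Conditions: H2 (1 atm), Pd/CaCO3 poisoned with Pb(OAc)2 (Lindlar catalyst), quinoline, EtOAc, rt, stopped after 2 equiv H2
Reagents that add atoms: none
Why: Lindlar semi-hydrogenation of terminal alkynes; the poisoned surface binds the alkyne much more strongly than the vinyl group that forms, and the aryl ketone, the benzylic C2–O1 bond and the tertiary allylic C–O bonds should not be reduced at one atmosphere and room temperature.

Step 4
Reactants: 6 (2S)-7,4'-bis(2-methylbut-3-en-2-yloxy)flavanone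
Product: 10 (2S)-7,4'-dihydroxy-8,3'-bis(3-methylbut-2-enyl)flavanone, via ring A ortho-dienone 7 (not isolated), via half-rearranged phenol 8 (not isolated), via ring B ortho-dienone 9 (not isolated)
Conditions: degassed xylene, 130 °C, sealed tube, Ar, base-washed glass
Reagents that add atoms: none
Why: Each aryl 1,1-dimethylallyl ether should undergo a concerted suprafacial [3,3] shift through a chair-like six-membered transition state in which the O–C(tertiary) bond breaks while the vinyl terminus bonds to an ortho carbon, so that allylic transposition turns the tertiary ether into a CH2-linked prenyl group. The ortho-dienones 7 and 9 regain aromaticity by tautomerisation, which makes each shift irreversible and leads through phenol 8 to 10. The closest known reaction type is the aromatic Claisen rearrangement of aryl 1,1-dimethylallyl ethers to ortho-prenylphenols, known for 7-oxygenated chromanone, coumarin and flavanone ethers. No ring is closed and no lasting stereocentre is made: the sp3 carbon of each dienone is erased on enolisation, and no bond to C2 is broken. The selectivity needed is the ortho site on ring A; C8 should be favoured because the Kekulé form that lets both O1 and O7 conjugate with the C4 carbonyl places the double bond between C7 and C8, and any C6 isomer converges on 14 after steps 5 to 7. Ring B needs no selectivity because C3' and C5' are equivalent by rotation. The gem-dimethyl group weakens the O–C bond and relieves strain in the transition state, so the shift should run near 130 °C, well below what simple allyl ethers need. The neutral aprotic medium withholds the base that opens ring C and the acid that ionises the ether or cyclises the products to chromans.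

Step 5
Reactants: 10 (2S)-7,4'-dihydroxy-8,3'-bis(3-methylbut-2-enyl)flavanone; 3 methyl 2-methylbut-3-yn-2-yl carbonate
Product: 11 (2S)-4'-hydroxy-7-(2-methylbut-3-yn-2-yloxy)-8,3'-bis(3-methylbut-2-enyl)flavanone
Conditions: 3 (1.1 equiv), DBU (1.0 equiv), CuCl2·2H2O (2 mol%), MeCN, 0 °C
Reagents that add atoms: none
Why: The same copper-catalysed propargylic etherification, run with one equivalent of base: the 7-hydroxyl is para to the C4 carbonyl and markedly more acidic than the 4'-hydroxyl, so the 7-phenoxide is the anion present and the one that should capture the allenylidene. The nucleophile attacks a remote, unhindered carbon of the copper intermediate, so the ortho prenyl group at C8 should be tolerated.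

Step 6
Reactants: 11 (2S)-4'-hydroxy-7-(2-methylbut-3-yn-2-yloxy)-8,3'-bis(3-methylbut-2-enyl)flavanone
Product: 12 (2S)-4'-hydroxy-7-(2-methylbut-3-en-2-yloxy)-8,3'-bis(3-methylbut-2-enyl)flavanone
Conditions: H2 (1 atm), Pd/CaCO3 poisoned with Pb(OAc)2 (Lindlar catalyst), quinoline, EtOAc, rt, stopped after 1 equiv H2
Reagents that add atoms: none
Why: Lindlar semi-hydrogenation; the terminal alkyne should be reduced to the vinyl group while the two trisubstituted prenyl alkenes, which do not compete for the poisoned catalyst, remain.

Step 7
Reactants: 12 (2S)-4'-hydroxy-7-(2-methylbut-3-en-2-yloxy)-8,3'-bis(3-methylbut-2-enyl)flavanone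
Product: 14 (2S)-7,4'-dihydroxy-6,8,3'-tris(3-methylbut-2-enyl)flavanone (target), via C6 ortho-dienone 13 (not isolated)
Conditions: degassed xylene, 125–130 °C, sealed tube, Ar, base-washed glass
Reagents that add atoms: none
Why: Aromatic Claisen rearrangement: a chair [3,3] shift from O7 to C6 gives dienone 13, which tautomerises to the phenol. C8 is occupied and the para carbon C4a is a ring-fusion atom, so a shift towards C8 can only revert, and the ortho substituent at C8 raises the ground-state strain of the ether in favour of the productive shift. No stereocentre is formed, C2 is untouched, and the free 4'-hydroxyl cannot acquire a further prenyl group.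

## Compound list

1 | 2-methylbut-3-yn-2-ol | CC(C)(O)C#C | starting material
2 | lithium 2-methylbut-3-yn-2-olate | [Li+].[O-]C(C)(C)C#C | intermediate (not isolated)
3 | methyl 2-methylbut-3-yn-2-yl carbonate | COC(=O)OC(C)(C)C#C | intermediate
4 | (S)-liquiritigenin, (2S)-7,4'-dihydroxyflavanone | O=C1C[C@@H](c2ccc(O)cc2)Oc2cc(O)ccc21 | starting material
5 | (2S)-7,4'-bis(2-methylbut-3-yn-2-yloxy)flavanone | C#CC(C)(C)Oc1ccc([C@@H]2CC(=O)c3ccc(OC(C)(C)C#C)cc3O2)cc1 | intermediate
6 | (2S)-7,4'-bis(2-methylbut-3-en-2-yloxy)flavanone | C=CC(C)(C)Oc1ccc([C@@H]2CC(=O)c3ccc(OC(C)(C)C=C)cc3O2)cc1 | intermediate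
7 | (2S)-8-(3-methylbut-2-enyl)-2-[4-(2-methylbut-3-en-2-yloxy)phenyl]-2,3-dihydro-4H-chromene-4,7(8H)-dione, both C8 epimers | C=CC(C)(C)Oc1ccc([C@@H]2CC(=O)C3=C(O2)C(CC=C(C)C)C(=O)C=C3)cc1 | intermediate (not isolated)
8 | (2S)-7-hydroxy-8-(3-methylbut-2-enyl)-4'-(2-methylbut-3-en-2-yloxy)flavanone | C=CC(C)(C)Oc1ccc([C@@H]2CC(=O)c3ccc(O)c(CC=C(C)C)c3O2)cc1 | intermediate (not isolated)
9 | 4-[(2S)-7-hydroxy-8-(3-methylbut-2-enyl)-4-oxochroman-2-yl]-6-(3-methylbut-2-enyl)cyclohexa-2,4-dien-1-one, both C6 epimers of the dienone ring | CC(C)=CCC1C=C([C@@H]2CC(=O)c3ccc(O)c(CC=C(C)C)c3O2)C=CC1=O | intermediate (not isolated)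
10 | (2S)-7,4'-dihydroxy-8,3'-bis(3-methylbut-2-enyl)flavanone | CC(C)=CCc1cc([C@@H]2CC(=O)c3ccc(O)c(CC=C(C)C)c3O2)ccc1O | intermediate
11 | (2S)-4'-hydroxy-7-(2-methylbut-3-yn-2-yloxy)-8,3'-bis(3-methylbut-2-enyl)flavanone | CC(C)=CCc1cc([C@@H]2CC(=O)c3ccc(OC(C)(C)C#C)c(CC=C(C)C)c3O2)ccc1O | intermediate
12 | (2S)-4'-hydroxy-7-(2-methylbut-3-en-2-yloxy)-8,3'-bis(3-methylbut-2-enyl)flavanone | CC(C)=CCc1cc([C@@H]2CC(=O)c3ccc(OC(C)(C)C=C)c(CC=C(C)C)c3O2)ccc1O | intermediate
13 | (2S)-2-[4-hydroxy-3-(3-methylbut-2-enyl)phenyl]-6,8-bis(3-methylbut-2-enyl)-2,3-dihydro-4H-chromene-4,7(6H)-dione, both C6 epimers | CC(C)=CCc1cc([C@@H]2CC(=O)C3=CC(CC=C(C)C)C(=O)C(CC=C(C)C)=C3O2)ccc1O | intermediate (not isolated)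
14 | (2S)-7,4'-dihydroxy-6,8,3'-tris(3-methylbut-2-enyl)flavanone | CC(C)=CCc1cc([C@@H]2CC(=O)c3cc(CC=C(C)C)c(O)c(CC=C(C)C)c3O2)ccc1O | target

## Step count and least certain steps

Total: 7 steps. Longest linear sequence: 7 steps (1 → 3 → 5 → 6 → 10 → 11 → 12 → 14); counted from the flavanone 4 it is 6 steps.

**Step 4 (key step).** The most likely failure is heterolysis of the tertiary O–C bond instead of rearrangement. It is most probable at O7, whose aryloxide is stabilised by the para carbonyl, and would strip the allyl group as a diene and return the phenol. Incomplete selection between C8 and C6 is harmless, because both isomers converge after steps 5 to 7. Prolonged heating could erode the configuration at C2 by reversible opening of ring C. Fallback, from 4 back to the route at 10: both phenols of 4 are etherified without base by a Mitsunobu reaction with 3-methylbut-2-en-1-ol (PPh3, DIAD, THF, 0 °C) to give (2S)-7,4'-bis(3-methylbut-2-enyloxy)flavanone F1. The primary prenyl ethers are then moved to the ortho carbons by the clay-promoted [1,3] shift (montmorillonite K10, an acidic aluminosilicate clay, CH2Cl2, 0 °C), which gives 10. This replaces the thermal [3,3] shift of a tertiary ether by a low-temperature ion-pair recombination of a primary ether.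

**Step 2.** The most likely failure is racemisation by reversible ring opening while the 4'-hydroxyl is still free and an amidine base is present. The second risk is incomplete etherification of the less acidic 4'-hydroxyl. Fallback, from 4 directly to 6 (replacing steps 2 and 3): the tertiary allyl ethers are made in one step by allylic etherification catalysed by zerovalent palladium, with no amine base. The reagent is tert-butyl 2-methylbut-3-en-2-yl carbonate F2, prepared from 2-methylbut-3-en-2-ol, n-BuLi and Boc2O. With Pd(PPh3)4 in THF at 0 °C the phenols attack the more substituted allyl terminus under kinetic control, which gives 6. The reaction is kept cold and short so that the electron-poor O7 ether does not re-ionise to the linear isomer.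

**Step 5.** The most likely failure is loss of site selectivity between O7 and O4' through proton exchange between the two phenols or local excess of base. Any 4'-ether would deliver a second prenyl group to ring B in step 7. Fallback, from 10 back to the route at 11:
- Both phenols are silylated (TIPSOTf, 2,6-lutidine, CH2Cl2, 0 °C) to give (2S)-7,4'-bis(triisopropylsilyloxy)-8,3'-bis(3-methylbut-2-enyl)flavanone F3.
- The silyl ether at O7, activated by the para carbonyl, is cleaved selectively by acetate-catalysed solvolysis (LiOAc, DMF/H2O, 50 °C) to give (2S)-7-hydroxy-4'-(triisopropylsilyloxy)-8,3'-bis(3-methylbut-2-enyl)flavanone F4.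
- F4 is etherified with 3 as in step 5, now with no competing phenol, to give (2S)-7-(2-methylbut-3-yn-2-yloxy)-4'-(triisopropylsilyloxy)-8,3'-bis(3-methylbut-2-enyl)flavanone F5.
- Buffered fluoride (TBAF/AcOH 1:1, THF, 0 °C) removes the remaining silyl group and gives 11.

**Step 7.** The most likely failure is the same heterolysis as in step 4, made worse by the crowding of the O7 ether between C8-prenyl and the incoming C6 site, so that dealkylation back to 10 competes with the shift. Long heating could also cyclise a prenyl group onto its phenol. Fallback, from 10 back to the route at 14:
- The more acidic 7-hydroxyl is allylated under Mitsunobu conditions (prop-2-en-1-ol, PPh3, DIAD, THF, 0 °C) to give (2S)-7-allyloxy-4'-hydroxy-8,3'-bis(3-methylbut-2-enyl)flavanone F6. If the selectivity is insufficient, the silyl-protected phenol F4 is used in the same way.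
- The primary allyl ether, which has no ionisation pathway, is rearranged thermally (mesitylene, 185 °C) to (2S)-6-allyl-7,4'-dihydroxy-8,3'-bis(3-methylbut-2-enyl)flavanone F7.
- Cross-metathesis with 2-methylbut-2-ene (second-generation Grubbs catalyst, CH2Cl2, 40 °C) converts the allyl group into prenyl and gives 14. The existing prenyl groups are degenerate partners and stay unchanged.
- The higher temperature of this Claisen step makes a check of the enantiomeric purity necessary.

## Further compounds

F1 | step 4 | (2S)-7,4'-bis(3-methylbut-2-enyloxy)flavanone | CC(C)=CCOc1ccc([C@@H]2CC(=O)c3ccc(OCC=C(C)C)cc3O2)cc1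
F2 | step 2 | tert-butyl 2-methylbut-3-en-2-yl carbonate | C=CC(C)(C)OC(=O)OC(C)(C)C
F3 | step 5 | (2S)-7,4'-bis(triisopropylsilyloxy)-8,3'-bis(3-methylbut-2-enyl)flavanone | CC(C)=CCc1cc([C@@H]2CC(=O)c3ccc(O[Si](C(C)C)(C(C)C)C(C)C)c(CC=C(C)C)c3O2)ccc1O[Si](C(C)C)(C(C)C)C(C)C
F4 | step 5 | (2S)-7-hydroxy-4'-(triisopropylsilyloxy)-8,3'-bis(3-methylbut-2-enyl)flavanone | CC(C)=CCc1cc([C@@H]2CC(=O)c3ccc(O)c(CC=C(C)C)c3O2)ccc1O[Si](C(C)C)(C(C)C)C(C)C
F5 | step 5 | (2S)-7-(2-methylbut-3-yn-2-yloxy)-4'-(triisopropylsilyloxy)-8,3'-bis(3-methylbut-2-enyl)flavanone | CC(C)=CCc1cc([C@@H]2CC(=O)c3ccc(OC(C)(C)C#C)c(CC=C(C)C)c3O2)ccc1O[Si](C(C)C)(C(C)C)C(C)C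
F6 | step 7 | (2S)-7-allyloxy-4'-hydroxy-8,3'-bis(3-methylbut-2-enyl)flavanone | CC(C)=CCc1cc([C@@H]2CC(=O)c3ccc(OCC=C)c(CC=C(C)C)c3O2)ccc1O
F7 | step 7 | (2S)-6-allyl-7,4'-dihydroxy-8,3'-bis(3-methylbut-2-enyl)flavanone | CC(C)=CCc1cc([C@@H]2CC(=O)c3cc(CC=C)c(O)c(CC=C(C)C)c3O2)ccc1O
A1 | alternative 1 | 3-(triisopropylsilyloxy)-2,4-bis(3-methylbut-2-enyl)phenol | CC(C)=CCc1ccc(O)c(CC=C(C)C)c1O[Si](C(C)C)(C(C)C)C(C)C
A2 | alternative 1 | 2-(3-methylbut-2-enyl)cyclobut-2-en-1-one | O=C1CC=C1CC=C(C)C
A3 | alternative 1 | triisopropyl(5-methylhex-4-en-1-ynyloxy)silane | CC(C)=CCC#CO[Si](C(C)C)(C(C)C)C(C)C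
A4 | alternative 1 | 4-hydroxy-3-(3-methylbut-2-enyl)benzaldehyde | CC(C)=CCc1cc(C=O)ccc1O
A5 | alternative 2 | (2S,4R)-7,4'-bis(methoxymethoxy)-6,8,3'-tris(3-methylbut-2-enyl)flavan-4-ol | CC(C)=CCc1cc([C@@H]2C[C@@H](O)c3cc(CC=C(C)C)c(OCOC)c(CC=C(C)C)c3O2)ccc1OCOC
A6 | alternative 2 | (1R,3S)-1-[2-bromo-4-(methoxymethoxy)-3,5-bis(3-methylbut-2-enyl)phenyl]-3-[4-(methoxymethoxy)-3-(3-methylbut-2-enyl)phenyl]propane-1,3-diol | CC(C)=CCc1cc([C@@H](O)C[C@@H](O)c2cc(CC=C(C)C)c(OCOC)c(CC=C(C)C)c2Br)ccc1OCOC
A7 | alternative 3 | (2S)-7,4'-bis(tert-butyldimethylsilyloxy)-6,8,3'-tris(3-methylbut-2-enyl)flavanone | CC(C)=CCc1cc([C@@H]2CC(=O)c3cc(CC=C(C)C)c(O[Si](C)(C)C(C)(C)C)c(CC=C(C)C)c3O2)ccc1O[Si](C)(C)C(C)(C)C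
A8 | alternative 3 | racemic 7-(tert-butyldimethylsilyloxy)-2-[4-(tert-butyldimethylsilyloxy)-3-(3-methylbut-2-enyl)phenyl]-4-methylene-6,8-bis(3-methylbut-2-enyl)-4H-1,3-benzodioxine | C=C1OC(c2ccc(O[Si](C)(C)C(C)(C)C)c(CC=C(C)C)c2)Oc2c1cc(CC=C(C)C)c(O[Si](C)(C)C(C)(C)C)c2CC=C(C)C
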